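**Retrosynthetic overview**
1. Target 9 ⇒ 4,6-dibromo-3-(methylsulfanyl)indole 7 by a late C2–Br disconnection (electrophilic bromination).
2. 7 ⇒ sulfenylated nitro enamine 5 by the key N1–C2 disconnection (reductive C–N ring closure, Leimgruber–Batcho type).
3. 5 ⇒ nitro enamine 4 by a C3–S disconnection (new C-sulfenylation of the enamine with MeSSO2Me).
4. 4 ⇒ 2,4-dibromo-6-nitrotoluene 1 + DMF dimethyl acetal 2 (benzylic condensation).
5. Ring order: the benzene ring is bought with both bromines in place; only the pyrrole ring is built, and it is closed last through N1–C2.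

Assumption: the target has no stereocentre or other stereo-element, so no stereocontrol is needed; compound 1 is taken as a catalogue chemical.

**Route**

Step 1
Reactants: 1 2,4-dibromo-6-nitrotoluene (1,5-dibromo-2-methyl-3-nitrobenzene); 2 N,N-dimethylformamide dimethyl acetal; 3 S-methyl methanethiosulfonate
Product: 5 2-(2,4-dibromo-6-nitrophenyl)-N,N-dimethyl-2-(methylsulfanyl)ethen-1-amine, via nitro enamine 4 (not isolated)
Conditions: 2 (1.5 equiv), DMF, 110 °C; evaporate volatiles; then 3 (1.05 equiv), Et3N (1.5 equiv), CH2Cl2, −20 °C → rt; short basic-alumina plug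
Reagents that add atoms: N,N-dimethylformamide dimethyl acetal, COC(OC)N(C)C; S-methyl methanethiosulfonate, CS(=O)(=O)SC
Why: Proposed new method: the methyl group ortho to NO2 condenses with DMF-DMA in the usual Leimgruber–Batcho way to enamine 4, whose benzylic β-carbon (kept nucleophilic because the 2,6-disubstituted nitroarene is twisted out of conjugation) attacks the sulfenyl sulfur of the thiosulfonate with loss of methanesulfinate, and Et3N deprotonates the resulting α-thio iminium to the tetrasubstituted enamine 5 (E/Z mixture, no stereocentre); the closest known reaction types are α-sulfenylation of ketone enamines with thiosulfonates or sulfenyl chlorides and C-acylation of Leimgruber–Batcho enamines, whereas C-sulfenylation of a β-amino-2-nitrostyrene has not been shown.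

Step 2
Reactants: 5 2-(2,4-dibromo-6-nitrophenyl)-N,N-dimethyl-2-(methylsulfanyl)ethen-1-amine
Product: 7 4,6-dibromo-3-(methylsulfanyl)-1H-indole, via amino enamine 6 (not isolated)
Conditions: Fe powder (6 equiv), AcOH/EtOH 1:1, 80 °C
Reagents that add atoms: none
Why: Leimgruber–Batcho reductive cyclization: Fe/AcOH reduces only the nitro group (aryl C–Br and C–S are inert to it), the aniline nitrogen of 6 attacks the C-protonated enamine (α-thio iminium) carbon to form the N1–C2 bond, and loss of dimethylamine aromatises the 2-(dimethylamino)indoline to the indole; no stereocentre is formed.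

Step 3
Reactants: 7 4,6-dibromo-3-(methylsulfanyl)-1H-indole; 8 N-bromosuccinimide
Product: 9 2,4,6-tribromo-3-(methylsulfanyl)-1H-indole
Conditions: NBS (1.0 equiv), anhydrous CH2Cl2, −78 → 0 °C, dark
Reagents that add atoms: N-bromosuccinimide, O=C1CCC(=O)N1Br
Why: Electrophilic bromination of a 3-substituted indole: Br+ is taken up at C3/S (3-bromoindolenine or bromosulfonium), shifts to C2 and the ring rearomatises by loss of H+, while the benzenoid ring, deactivated by two bromines, stays untouched; no stereocentre is formed.

**Compound list**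
1 | 2,4-dibromo-6-nitrotoluene (1,5-dibromo-2-methyl-3-nitrobenzene) | Cc1c(Br)cc(Br)cc1[N+](=O)[O-] | starting material
2 | N,N-dimethylformamide dimethyl acetal | COC(OC)N(C)C | starting material
3 | S-methyl methanethiosulfonate | CS(=O)(=O)SC | starting material
4 | (E)-2-(2,4-dibromo-6-nitrophenyl)-N,N-dimethylethen-1-amine | CN(C)/C=C/c1c(Br)cc(Br)cc1[N+](=O)[O-] | intermediate (not isolated)
5 | 2-(2,4-dibromo-6-nitrophenyl)-N,N-dimethyl-2-(methylsulfanyl)ethen-1-amine (E/Z mixture, geometry lost on cyclization) | CN(C)C=C(SC)c1c(Br)cc(Br)cc1[N+](=O)[O-] | intermediate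
6 | 2-(2-amino-4,6-dibromophenyl)-N,N-dimethyl-2-(methylsulfanyl)ethen-1-amine (E/Z mixture) | CN(C)C=C(SC)c1c(N)cc(Br)cc1Br | intermediate (not isolated)
7 | 4,6-dibromo-3-(methylsulfanyl)-1H-indole | CSc1c[nH]c2cc(Br)cc(Br)c12 | intermediate
8 | N-bromosuccinimide | O=C1CCC(=O)N1Br | starting material
9 | 2,4,6-tribromo-3-(methylsulfanyl)-1H-indole (achiral) | CSc1c(Br)[nH]c2cc(Br)cc(Br)c12 | target

**Totals**
Total step count: 3. Longest linear sequence: 3 steps (1 → 5 → 7 → 9).

**Steps most likely to fail, with fallbacks**

Step 1 (the proposed new C-sulfenylation). The push–pull enamine 4 may be too weak a nucleophile for the thiosulfonate, or may be sulfenylated twice or hydrolysed. The fallback uses known chemistry and sets out from compound 4. It is cyclized first, under ordinary Leimgruber–Batcho conditions (Fe, AcOH, 80 °C), to 4,6-dibromo-1H-indole F1. The sulfur is then introduced by classical electrophilic C3-sulfenylation of the indole with methanesulfenyl chloride (from MeSSMe and SO2Cl2, CH2Cl2, −78 → 0 °C). This comes back to the route at compound 7; the C–S bond is made after the ring closure instead of before it.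

Step 2 (reductive cyclization of the thio-enamine). The α-thio iminium or aldehyde formed in hot acid could lose sulfur reductively or decompose before the amine closes the ring. The fallback sets out from compound 5 and separates reduction from cyclization. Acidic methanolysis (HC(OMe)3, TsOH, MeOH) gives 1,5-dibromo-2-[2,2-dimethoxy-1-(methylsulfanyl)ethyl]-3-nitrobenzene F2. Neutral nitro reduction (Fe, NH4Cl, EtOH/H2O) gives 3,5-dibromo-2-[2,2-dimethoxy-1-(methylsulfanyl)ethyl]aniline F3. Acid (TFA, CH2Cl2 or 1 M HCl/THF) then closes the amino acetal to the indole, as in the last stage of a Gassman indole synthesis. This comes back to the route at compound 7.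

Step 3 (C2 bromination). NBS may oxidise sulfur or over-brominate, and the product is acid- and light-sensitive. The fallback sets out from compound 7 and avoids electrophilic bromine at the indole. Iridium-catalysed C2–H borylation ([Ir(OMe)(cod)]2, dtbpy, B2pin2, THF, 60 °C; C5 and C7 are blocked by the flanking bromines) gives 4,6-dibromo-3-(methylsulfanyl)-2-(4,4,5,5-tetramethyl-1,3,2-dioxaborolan-2-yl)-1H-indole F4. Copper-mediated bromodeboronation (CuBr2, MeOH/H2O, 60 °C) then gives the target, coming back to the route at compound 9.

**Further compounds**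
F1 | step 1 | 4,6-dibromo-1H-indole | Brc1cc(Br)c2cc[nH]c2c1
F2 | step 2 | 1,5-dibromo-2-[2,2-dimethoxy-1-(methylsulfanyl)ethyl]-3-nitrobenzene (racemic) | COC(OC)C(SC)c1c(Br)cc(Br)cc1[N+](=O)[O-]
F3 | step 2 | 3,5-dibromo-2-[2,2-dimethoxy-1-(methylsulfanyl)ethyl]aniline (racemic) | COC(OC)C(SC)c1c(N)cc(Br)cc1Br
F4 | step 3 | 4,6-dibromo-3-(methylsulfanyl)-2-(4,4,5,5-tetramethyl-1,3,2-dioxaborolan-2-yl)-1H-indole | CSc1c(B2OC(C)(C)C(C)(C)O2)[nH]c2cc(Br)cc(Br)c12
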